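## The problem

Selaginellin has no ring fusion to negotiate. Everything hangs on one benzene, ring A, which carries four different carbon substituents on four adjacent positions: the quinone methide carbon on C1, a 4-hydroxyphenyl on C2, a hydroxymethyl on C5 and a (4-hydroxyphenyl)ethynyl on C6, while C3 and C4 are unsubstituted. The task is therefore regiochemical: each group must be placed beside the right neighbours on a ring that is crowded around C1 and C6. There is no stereocentre, and the exocyclic double bond has no E/Z descriptor because the cyclohexadienone ring is symmetric; the dienone and the phenol ring on the methide carbon also exchange roles by proton shift, so nothing configurational needs control. The fragile functions are the quinone methide (it adds nucleophiles and hydride), four free phenols, and the primary benzylic alcohol and the carbinol oxygen, both ortho to the alkyne and able to add to it under strong base, strong acid or π-acidic metals. This rules out a harsh last deprotection, since boron or aluminium halides would turn the benzylic alcohol into a halide and hot nucleophiles would cyclise alkoxides onto the alkyne. The phenols are therefore carried as silyl ethers and the quinone methide is formed last by dehydration of a triaryl carbinol. The feature that opens the key step is that C5–C6–C1–C2 of ring A has the connectivity of C3–C4–C5–C6 of a 2-pyrone built from an aroylacetate and a methylmalonyl unit, each position fixed by carbonyl chemistry, while the bare C3–C4 edge can come from an acetylene equivalent.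

## Retrosynthesis

**Quinone methide.** The exocyclic C=C of selaginellin 20 is cut by adding water across it, which gives pentahydroxy carbinol 19, and the four phenolic O–H bonds are traced to O–Si bonds in the tetrakis(triisopropylsilyl) ether 18. Against aryl methyl ethers, silyl ethers fall to buffered fluoride, which leaves the hydroxymethyl group and the alkyne alone. The forward reaction only needs fluoride kept non-basic and a mild acid to ionise the doubly 4-hydroxyphenyl-stabilised carbinol.

**Methide carbon.** In 18 both aryl–C bonds at the carbinol carbon are cut, leading to methyl ester 14 and two equivalents of aryllithium 16, made from aryl bromide 15; ketone 17 lies on the way. Against a Friedel–Crafts or cross-coupling construction, this uses the ester that the pyrone carries anyway and installs two identical rings in one operation. The forward step must force a nucleophile twice onto a carbonyl flanked by an aryl and an alkynyl group, which the slim alkyne and a reactive aryllithium should allow.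

**Benzylic oxygen.** The C–O bond of 14 is traced through bromide 13 to the C–H bond of the methyl group in 12. Carrying an oxygenated one-carbon unit through the pyrone would need a non-commercial alkoxymethylmalonyl chloride prone to β-elimination, so a plain methyl group is carried and oxidised on the electron-poor benzoate, before the triaryl carbinol exists. The forward reaction must brominate one benzylic methyl group without adding bromine to the diarylalkyne.

**Ring A (key disconnection).** In 12 the bonds C2–C3 and C4–C5 of ring A are cut, giving tetrasubstituted 2-pyrone 8 and norbornadiene 9; bridged lactone 10 and norbornene-fused cyclohexadiene 11 lie on the way. Against stepwise substitution of a preformed benzene, which would have to differentiate four adjacent positions, the cycloaddition takes the whole substitution pattern from the pyrone. No regiochemical question arises because the dienophile delivers two equal CH groups. The precursor is a monocyclic lactone with no crowded biaryl-type bonds still to be made. The forward reaction asks a fully substituted diene to react, hence a strained dienophile in excess and high temperature.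

**Alkyne.** In 8 the C(sp2)–C(sp) bond at pyrone C4 is cut to triflate 5 and terminal alkyne 7. Attaching the alkyne after ring A is formed would mean coupling at an aryl triflate wedged between an ester and a methyl group. At the pyrone stage the triflate is a vinylogous acyl triflate and couples readily.

**Pyrone.** Triflate 5 comes from 4-hydroxypyrone 4, whose C4–C5 and O1–C2 bonds are cut to β-keto ester 2 and methylmalonyl dichloride 3. This places the aryl group (from the ketone), the ester (from the active methylene), the future alkyne position (the new enolised carbonyl) and the methyl group (from the malonyl unit) in one step. The forward reaction needs C-acylation followed by lactonisation through the ketone enol oxygen.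

**Protecting groups.** β-Keto ester 2 is the triisopropylsilyl ether of commercial phenol 1, and alkyne 7 that of 4-ethynylphenol 6. Triisopropylsilyl is chosen over smaller silyl groups because it must survive dry HCl, amines, 190 °C, radical bromination, hot aqueous carbonate and an aryllithium.

## Roads not taken

**Alternative 1:** Ring A is cut at C4–C5 and C1=C2 at the cyclohexenone oxidation level. In a Robinson annulation, ethyl 5,5-bis(4-methoxyphenyl)-3-oxopentanoate A1 would add through its active methylene to 1-(4-methoxyphenyl)prop-2-en-1-one A2, and the γ-methylene would then condense with the aryl ketone to give cyclohexenone A3.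
- Merits: cheap reagents, no sealed tube, the benzhydryl carbon arrives with both aryl groups, and the C5 carbon arrives as an ester. In this last respect it is better than the chosen plan, which needs a radical bromination to oxidise a methyl group.
- Weak points: the aldol must go through the γ-carbon of A1, next to the benzhydryl group, onto an aryl ketone, and it forms a congested tetrasubstituted enone in competition with retro-Michael reaction and polymerisation of A2. A3 is also two oxidation levels below a benzene, so it must be dehydrogenated to a salicylate, its phenol sulfonylated and coupled with an alkyne at the most hindered position of the ring, and the triarylmethane C–H oxidised late beside an alkyne and a benzylic alcohol.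
- Comparison: this adds roughly nine or ten operations after A3. The chosen plan delivers ring A aromatic, with the alkyne in place, in the ring-forming step.

**Alternative 2:** Ring A is cut at C1–C2 and C5–C6. Heating triyne ester A4 would join its 1,3-diyne and its ynoate alkyne in a hexadehydro-Diels–Alder reaction, and the C3–C4 aryne would take two hydrogens from a cycloalkane solvent to give phthalide A5.
- Merits: this is the most convergent way to ring A. The carbinol carbon arrives fully arylated and at the right oxidation level, and C5 arrives oxygenated. In both respects it is as good as or better than the chosen plan.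
- Weak points: the lactone carbonyl of A5 sits on C6, where the target has an alkyne. It must therefore be reduced to the lactol level, homologated by one carbon (Seyferth–Gilbert type) and arylated, all next to the bulky silyloxytrityl group. The aryne reduction needs high dilution, and A4 needs an unsymmetrical diyne coupling and esterification of a hindered ynoic acid.
- Comparison: overall length is similar to the chosen plan. The chosen plan has on its side an alkyne introduced by a simple coupling on an activated triflate before the ring exists, and cheap condensation chemistry that can be run at normal concentration.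

**Alternative 3:** Ring A is cut at C3–C4 and C5–C6. In propargyl pyrone-3-carboxylate A6 the tethered alkyne would add across pyrone C3 and C6 and, after decarboxylative aromatisation, give phthalide A7.
- Merits: it is intramolecular, so no excess dienophile is needed, and C5 arrives oxygenated.
- Weak points: the ester tether must adopt its disfavoured s-cis conformation to reach the diene, so forcing conditions are still required. A6, with a benzhydryl group on C4, an aryl on C5 and hydrogen on C6, has no one-step condensation route comparable to that of 4. A7 then needs both the lactone-to-alkyne conversion of alternative 2 and a late benzhydryl C–H oxidation.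
- Comparison: it shares the pyrone logic of the chosen plan but spends more steps before and after the cycloaddition. The chosen plan pays only with the benzylic bromination.

Key step: step 6

Assumption: methylmalonyl dichloride 3, 4-ethynylphenol 6 and (4-bromophenoxy)triisopropylsilane 15 are taken as catalogue chemicals, and since the target carries no stereodescriptor no configuration is assigned anywhere.

## Route

Step 1
Reactants: 1 methyl 3-(4-hydroxyphenyl)-3-oxopropanoate
Product: 2 methyl 3-oxo-3-{4-[(triisopropylsilyl)oxy]phenyl}propanoate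
Conditions: TIPSCl (1.1 equiv), imidazole (2.2 equiv), DMF, 0 °C → rt
Reagents that add atoms: chlorotriisopropylsilane, CC(C)[Si](Cl)(C(C)C)C(C)C
Why: Phenol O-silylation under imidazole catalysis; the β-keto ester is not enol-silylated under these weakly basic conditions.

Step 2
Reactants: 2 methyl 3-oxo-3-{4-[(triisopropylsilyl)oxy]phenyl}propanoate; 3 methylmalonyl dichloride
Product: 4 methyl 4-hydroxy-3-methyl-2-oxo-6-{4-[(triisopropylsilyl)oxy]phenyl}-2H-pyran-5-carboxylate
Conditions: 3 (1.3 equiv), toluene, 90 °C, N2 sweep
Reagents that add atoms: none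
Why: Acylative pyrone annulation of a β-keto ester with a malonyl dichloride: C-acylation at the active methylene, then the enol oxygen of the aryl ketone closes the lactone on the second acyl chloride and the product rests as the 4-hydroxy-2-pyrone tautomer. The aryl silyl ether tolerates dry HCl, which is swept out.

Step 3
Reactants: 4 methyl 4-hydroxy-3-methyl-2-oxo-6-{4-[(triisopropylsilyl)oxy]phenyl}-2H-pyran-5-carboxylate
Product: 5 methyl 3-methyl-2-oxo-6-{4-[(triisopropylsilyl)oxy]phenyl}-4-{[(trifluoromethyl)sulfonyl]oxy}-2H-pyran-5-carboxylate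
Conditions: Tf2O (1.2 equiv), Et3N (1.5 equiv), CH2Cl2, −78 → 0 °C
Reagents that add atoms: trifluoromethanesulfonic anhydride, O=S(=O)(OS(=O)(=O)C(F)(F)F)C(F)(F)F
Why: O-Sulfonylation of the acidic 4-hydroxy-2-pyrone (a vinylogous carboxylic acid) at O4; 4-sulfonyloxy-2-pyrones are standard cross-coupling partners of this ring system.

Step 4
Reactants: 6 4-ethynylphenol
Product: 7 (4-ethynylphenoxy)triisopropylsilane
Conditions: TIPSCl (1.1 equiv), imidazole (2.2 equiv), CH2Cl2, 0 °C → rt
Reagents that add atoms: chlorotriisopropylsilane, CC(C)[Si](Cl)(C(C)C)C(C)C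
Why: Phenol O-silylation; it also stabilises the polymerisation-prone ethynylphenol, which is used promptly.

Step 5
Reactants: 5 methyl 3-methyl-2-oxo-6-{4-[(triisopropylsilyl)oxy]phenyl}-4-{[(trifluoromethyl)sulfonyl]oxy}-2H-pyran-5-carboxylate; 7 (4-ethynylphenoxy)triisopropylsilane
Product: 8 methyl 3-methyl-2-oxo-6-{4-[(triisopropylsilyl)oxy]phenyl}-4-({4-[(triisopropylsilyl)oxy]phenyl}ethynyl)-2H-pyran-5-carboxylate
Conditions: PdCl2(PPh3)2 (3 mol%), CuI (5 mol%), Et3N (3 equiv), THF, rt
Reagents that add atoms: none
Why: Sonogashira coupling; the 4-triflyloxy-2-pyrone is a vinylogous acyl triflate that adds quickly to zerovalent palladium, and the slim copper acetylide couples despite the flanking methyl and ester groups. Silyl ethers and the lactone tolerate triethylamine in THF at room temperature.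

Step 6
Reactants: 8 methyl 3-methyl-2-oxo-6-{4-[(triisopropylsilyl)oxy]phenyl}-4-({4-[(triisopropylsilyl)oxy]phenyl}ethynyl)-2H-pyran-5-carboxylate; 9 norbornadiene
Product: 12 methyl 3-methyl-6-{4-[(triisopropylsilyl)oxy]phenyl}-2-({4-[(triisopropylsilyl)oxy]phenyl}ethynyl)benzoate, via bridged lactone adduct 10 (not isolated), via norbornene-fused cyclohexadiene 11 (not isolated)
Conditions: 9 (20 equiv), BHT (cat.), 1,2-dichlorobenzene, sealed tube, 190 °C
Reagents that add atoms: none
Why: The pyrone, electron-poor through its lactone and C5 ester, acts as the diene, and one strained double bond of norbornadiene adds across pyrone C3 and C6 in a thermal [4+2] cycloaddition (the six-membered ring is closed by intermolecular cycloaddition, both new σ bonds being made in that event) to give bridged lactone 10. Cycloreversion of 10 expels CO2 and leaves the norbornene-fused cyclohexadiene 11, whose second retro-Diels–Alder (Alder–Rickert) step releases cyclopentadiene and is driven by aromatisation to 12. The closest known reaction type is the conversion of 2-pyrone carboxylates into benzoates with norbornadiene as an acetylene equivalent; the present case is that reaction on a fully substituted diene, which is why a sealed tube near 190 °C and a large excess of dienophile are specified. No stereocentre survives: the sp3 centres of 10 and 11, formed as endo/exo mixtures, are all erased on aromatisation. Regiochemistry does not arise because both dienophile carbons end as the unsubstituted C3 and C4 of ring A. The selectivity that matters is chemoselectivity for the strained alkene over the diarylalkyne already present in 8 and over a second pyrone molecule; ring strain, the twenty-fold excess and the unhindered approach of norbornadiene should secure it, and BHT suppresses radical polymerisation.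

Step 7
Reactants: 12 methyl 3-methyl-6-{4-[(triisopropylsilyl)oxy]phenyl}-2-({4-[(triisopropylsilyl)oxy]phenyl}ethynyl)benzoate
Product: 13 methyl 3-(bromomethyl)-6-{4-[(triisopropylsilyl)oxy]phenyl}-2-({4-[(triisopropylsilyl)oxy]phenyl}ethynyl)benzoate
Conditions: NBS (1.05 equiv), AIBN (5 mol%), PhCF3, 85 °C
Reagents that add atoms: N-bromosuccinimide, O=C1CCC(=O)N1Br
Why: Wohl–Ziegler bromination at the only benzylic C–H position; the low stationary bromine concentration and the apolar medium disfavour ionic addition to the alkyne and ring bromination. The benzylic radical cannot close onto the ortho alkyne without forming a four-membered ring or a 5-endo ring.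

Step 8
Reactants: 13 methyl 3-(bromomethyl)-6-{4-[(triisopropylsilyl)oxy]phenyl}-2-({4-[(triisopropylsilyl)oxy]phenyl}ethynyl)benzoate
Product: 14 methyl 3-(hydroxymethyl)-6-{4-[(triisopropylsilyl)oxy]phenyl}-2-({4-[(triisopropylsilyl)oxy]phenyl}ethynyl)benzoate
Conditions: CaCO3 (5 equiv), 1,4-dioxane/H2O (1:1), 100 °C
Reagents that add atoms: water, O
Why: Solvolysis of a primary benzylic bromide with carbonate as acid scavenger; the hindered methyl ester and the triisopropylsilyl ethers survive near-neutral water. Without a π-acidic metal or strong base the new alcohol does not add to the neighbouring alkyne, and lactonisation is impossible because the ester is meta.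

Step 9
Reactants: 14 methyl 3-(hydroxymethyl)-6-{4-[(triisopropylsilyl)oxy]phenyl}-2-({4-[(triisopropylsilyl)oxy]phenyl}ethynyl)benzoate; 15 (4-bromophenoxy)triisopropylsilane
Product: 18 [3-(hydroxymethyl)-6-{4-[(triisopropylsilyl)oxy]phenyl}-2-({4-[(triisopropylsilyl)oxy]phenyl}ethynyl)phenyl]bis{4-[(triisopropylsilyl)oxy]phenyl}methanol, via 4-(triisopropylsilyloxy)phenyllithium 16 (not isolated), via diaryl ketone 17 (not isolated)
Conditions: 15 (5 equiv), n-BuLi (4.8 equiv), THF, −78 °C; then 14, −78 °C → rt; H2O
Reagents that add atoms: none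
Why: Bromine–lithium exchange gives 16; one equivalent deprotonates the primary alcohol and two add to the ester through ketone 17 (double addition of an organolithium to a benzoate), the linear alkynyl neighbour leaving one face of the carbonyl accessible. Lithium alkoxides in THF are poor nucleophiles toward the electron-rich diarylalkyne, so cyclisation is not expected at these temperatures.

Step 10
Reactants: 18 [3-(hydroxymethyl)-6-{4-[(triisopropylsilyl)oxy]phenyl}-2-({4-[(triisopropylsilyl)oxy]phenyl}ethynyl)phenyl]bis{4-[(triisopropylsilyl)oxy]phenyl}methanol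
Product: 20 selaginellin, via pentahydroxy carbinol 19 (not isolated)
Conditions: Bu4NF (6 equiv), AcOH (6 equiv), THF, 0 °C → rt; then 1 M HCl, rt
Reagents that add atoms: none
Why: Fluoride cleaves the four aryl O–Si bonds, and the acetic acid buffer keeps phenoxides and alkoxides protonated so that neither oxygen ortho to the alkyne adds to it. On acidification carbinol 19 ionises to a cation stabilised by two 4-hydroxyphenyl groups and loses a phenolic proton, the known dehydration of 4-hydroxytrityl alcohols to fuchsone-type quinone methides; no stereo element is created.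

## Compound list

1 | methyl 3-(4-hydroxyphenyl)-3-oxopropanoate | COC(=O)CC(=O)c1ccc(O)cc1 | starting material
2 | methyl 3-oxo-3-{4-[(triisopropylsilyl)oxy]phenyl}propanoate | COC(=O)CC(=O)c1ccc(O[Si](C(C)C)(C(C)C)C(C)C)cc1 | intermediate
3 | methylmalonyl dichloride | CC(C(Cl)=O)C(Cl)=O | starting material
4 | methyl 4-hydroxy-3-methyl-2-oxo-6-{4-[(triisopropylsilyl)oxy]phenyl}-2H-pyran-5-carboxylate | CC1=C(O)C(C(=O)OC)=C(c2ccc(O[Si](C(C)C)(C(C)C)C(C)C)cc2)OC1=O | intermediate
5 | methyl 3-methyl-2-oxo-6-{4-[(triisopropylsilyl)oxy]phenyl}-4-{[(trifluoromethyl)sulfonyl]oxy}-2H-pyran-5-carboxylate | CC1=C(OS(=O)(=O)C(F)(F)F)C(C(=O)OC)=C(c2ccc(O[Si](C(C)C)(C(C)C)C(C)C)cc2)OC1=O | intermediate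
6 | 4-ethynylphenol | C#Cc1ccc(O)cc1 | starting material
7 | (4-ethynylphenoxy)triisopropylsilane | C#Cc1ccc(O[Si](C(C)C)(C(C)C)C(C)C)cc1 | intermediate
8 | methyl 3-methyl-2-oxo-6-{4-[(triisopropylsilyl)oxy]phenyl}-4-({4-[(triisopropylsilyl)oxy]phenyl}ethynyl)-2H-pyran-5-carboxylate | CC1=C(C#Cc2ccc(O[Si](C(C)C)(C(C)C)C(C)C)cc2)C(C(=O)OC)=C(c2ccc(O[Si](C(C)C)(C(C)C)C(C)C)cc2)OC1=O | intermediate
9 | norbornadiene (bicyclo[2.2.1]hepta-2,5-diene) | C1=CC2C=CC1C2 | starting material
10 | bridged lactone adduct of 8 and 9 (2-oxabicyclo[2.2.2]oct-5-en-3-one fused to a norbornene; diastereomer mixture, configuration not defined) | CC12C(=O)OC(c3ccc(O[Si](C(C)C)(C(C)C)C(C)C)cc3)(C(C(=O)OC)=C1C#Cc1ccc(O[Si](C(C)C)(C(C)C)C(C)C)cc1)C1C2C2C=CC1C2 | intermediate (not isolated)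
11 | methyl 5-methyl-8-{4-[(triisopropylsilyl)oxy]phenyl}-6-({4-[(triisopropylsilyl)oxy]phenyl}ethynyl)-1,4,4a,8a-tetrahydro-1,4-methanonaphthalene-7-carboxylate (diastereomer mixture) | CC1=C(C#Cc2ccc(O[Si](C(C)C)(C(C)C)C(C)C)cc2)C(C(=O)OC)=C(c2ccc(O[Si](C(C)C)(C(C)C)C(C)C)cc2)C2C1C1C=CC2C1 | intermediate (not isolated)
12 | methyl 3-methyl-6-{4-[(triisopropylsilyl)oxy]phenyl}-2-({4-[(triisopropylsilyl)oxy]phenyl}ethynyl)benzoate | COC(=O)c1c(-c2ccc(O[Si](C(C)C)(C(C)C)C(C)C)cc2)ccc(C)c1C#Cc1ccc(O[Si](C(C)C)(C(C)C)C(C)C)cc1 | intermediate
13 | methyl 3-(bromomethyl)-6-{4-[(triisopropylsilyl)oxy]phenyl}-2-({4-[(triisopropylsilyl)oxy]phenyl}ethynyl)benzoate | COC(=O)c1c(-c2ccc(O[Si](C(C)C)(C(C)C)C(C)C)cc2)ccc(CBr)c1C#Cc1ccc(O[Si](C(C)C)(C(C)C)C(C)C)cc1 | intermediate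
14 | methyl 3-(hydroxymethyl)-6-{4-[(triisopropylsilyl)oxy]phenyl}-2-({4-[(triisopropylsilyl)oxy]phenyl}ethynyl)benzoate | COC(=O)c1c(-c2ccc(O[Si](C(C)C)(C(C)C)C(C)C)cc2)ccc(CO)c1C#Cc1ccc(O[Si](C(C)C)(C(C)C)C(C)C)cc1 | intermediate
15 | (4-bromophenoxy)triisopropylsilane | Brc1ccc(O[Si](C(C)C)(C(C)C)C(C)C)cc1 | starting material
16 | {4-[(triisopropylsilyl)oxy]phenyl}lithium | [Li]c1ccc(O[Si](C(C)C)(C(C)C)C(C)C)cc1 | intermediate (not isolated)
17 | [3-(hydroxymethyl)-6-{4-[(triisopropylsilyl)oxy]phenyl}-2-({4-[(triisopropylsilyl)oxy]phenyl}ethynyl)phenyl]{4-[(triisopropylsilyl)oxy]phenyl}methanone (present in the flask as its lithium alkoxide) | O=C(c1ccc(O[Si](C(C)C)(C(C)C)C(C)C)cc1)c1c(-c2ccc(O[Si](C(C)C)(C(C)C)C(C)C)cc2)ccc(CO)c1C#Cc1ccc(O[Si](C(C)C)(C(C)C)C(C)C)cc1 | intermediate (not isolated)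
18 | [3-(hydroxymethyl)-6-{4-[(triisopropylsilyl)oxy]phenyl}-2-({4-[(triisopropylsilyl)oxy]phenyl}ethynyl)phenyl]bis{4-[(triisopropylsilyl)oxy]phenyl}methanol | OC(c1ccc(O[Si](C(C)C)(C(C)C)C(C)C)cc1)(c1ccc(O[Si](C(C)C)(C(C)C)C(C)C)cc1)c1c(-c2ccc(O[Si](C(C)C)(C(C)C)C(C)C)cc2)ccc(CO)c1C#Cc1ccc(O[Si](C(C)C)(C(C)C)C(C)C)cc1 | intermediate
19 | [3-(hydroxymethyl)-6-(4-hydroxyphenyl)-2-[(4-hydroxyphenyl)ethynyl]phenyl]bis(4-hydroxyphenyl)methanol | OC(c1ccc(O)cc1)(c1ccc(O)cc1)c1c(-c2ccc(O)cc2)ccc(CO)c1C#Cc1ccc(O)cc1 | intermediate (not isolated)
20 | selaginellin, 4-{[3-(hydroxymethyl)-6-(4-hydroxyphenyl)-2-[(4-hydroxyphenyl)ethynyl]phenyl](4-hydroxyphenyl)methylidene}cyclohexa-2,5-dien-1-one | O=C1C=CC(=C(c2ccc(O)cc2)c2c(-c3ccc(O)cc3)ccc(CO)c2C#Cc2ccc(O)cc2)C=C1 | target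

## Step count and risks

Total: 10 steps. Longest linear sequence: 9 steps (1, 2, 3, 5, 6, 7, 8, 9, 10); step 4 is a one-step side branch.

**Step 6 (key step).** The most likely failure is a slow first cycloaddition of the tetrasubstituted diene, so that at the temperature needed the pyrone is consumed by other paths: re-addition of the liberated cyclopentadiene, or reaction through its own alkyne. The fallback sets out from 8 and returns at 12. It changes the acetylene equivalent from a strained alkene lost by cycloreversion to an enol ether lost by elimination. Heating 8 with excess ethyl vinyl ether in a sealed tube at about 130 °C should give, by inverse-electron-demand Diels–Alder reaction and decarboxylation, methyl 4-ethoxy-5-methyl-2-{4-[(triisopropylsilyl)oxy]phenyl}-6-({4-[(triisopropylsilyl)oxy]phenyl}ethynyl)cyclohexa-1,5-diene-1-carboxylate F1 (racemic; the position of the ethoxy group is immaterial). TsOH in toluene should then eliminate ethanol to give 12.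

**Step 2.** Methylmalonyl dichloride may self-condense through its ketene, or acylation may stop at an open O- or C-acyl stage without ring closure, and HCl may erode the silyl ether. The fallback sets out from 2 and returns at 4, separating the two bond formations. C-Acylation of the magnesium enolate of 2 (MgCl2, Et3N, MeCN) with methyl 3-chloro-2-methyl-3-oxopropanoate should give dimethyl 2-methyl-3-oxo-4-{4-[(triisopropylsilyl)oxy]benzoyl}pentanedioate F2. Heating F2 with DBU in toluene should close the lactone through the ketone enol oxygen, with loss of methanol, to give 4.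

**Step 7.** Bromine may add across the electron-rich diarylalkyne, or ring or double bromination may compete with monobromination. The fallback sets out from 5 and returns at 14, moving the bromination to a stage without the alkyne.
- Triflate 5 and norbornadiene 9 under the conditions of step 6 should pass through the bridged lactone triflate F3 and the norbornene-fused cyclohexadiene triflate F4 (neither isolated) to methyl 3-methyl-6-{4-[(triisopropylsilyl)oxy]phenyl}-2-{[(trifluoromethyl)sulfonyl]oxy}benzoate F5.
- NBS/AIBN should give the bromomethyl aryl triflate F6, and CaCO3 in aqueous dioxane the hydroxymethyl aryl triflate F7.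
- Sonogashira coupling of F7 with 7 (Pd(OAc)2, XPhos, CuI, Et3N, MeCN, 60 °C) should give 14.

The price is a coupling at a doubly ortho-substituted aryl triflate.

**Step 9.** The addition may stall at ketone 17, or not start, because the carbonyl lies between two ortho substituents; long warming to force it invites alkoxide addition to the alkyne. The fallback sets out from 14 and returns at 19 (and so at 20). It builds the carbinol one aryl group at a time from the aldehyde.
- TBSCl/imidazole should give the tert-butyldimethylsilyl ether of 14 F8.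
- i-Bu2AlH (CH2Cl2, −78 °C) should reduce the ester to the benzylic alcohol F9, and MnO2 should oxidise it to the aldehyde F10.
- Aryllithium 16 should add to the unhindered formyl group to give the secondary diarylmethanol F11 (racemic), and Dess–Martin periodinane should give the ketone F12.
- A second portion of 16, transmetalated with CeCl3 if needed, should give the carbinol F13, the tert-butyldimethylsilyl ether of 18.
- Under the conditions of step 10, F13 should lose all five silyl groups to give 19 and then 20.

## Further compounds

F1 | step 6 | methyl 4-ethoxy-5-methyl-2-{4-[(triisopropylsilyl)oxy]phenyl}-6-({4-[(triisopropylsilyl)oxy]phenyl}ethynyl)cyclohexa-1,5-diene-1-carboxylate (racemic) | CCOC1CC(c2ccc(O[Si](C(C)C)(C(C)C)C(C)C)cc2)=C(C(=O)OC)C(C#Cc2ccc(O[Si](C(C)C)(C(C)C)C(C)C)cc2)=C1C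
F2 | step 2 | dimethyl 2-methyl-3-oxo-4-{4-[(triisopropylsilyl)oxy]benzoyl}pentanedioate | COC(=O)C(C)C(=O)C(C(=O)OC)C(=O)c1ccc(O[Si](C(C)C)(C(C)C)C(C)C)cc1
F3 | step 7 | bridged lactone adduct of 5 and norbornadiene (2-oxabicyclo[2.2.2]oct-5-en-3-one triflate fused to a norbornene; diastereomer mixture) | CC12C(=O)OC(c3ccc(O[Si](C(C)C)(C(C)C)C(C)C)cc3)(C(C(=O)OC)=C1OS(=O)(=O)C(F)(F)F)C1C2C2C=CC1C2
F4 | step 7 | methyl 5-methyl-8-{4-[(triisopropylsilyl)oxy]phenyl}-6-{[(trifluoromethyl)sulfonyl]oxy}-1,4,4a,8a-tetrahydro-1,4-methanonaphthalene-7-carboxylate (diastereomer mixture) | CC1=C(OS(=O)(=O)C(F)(F)F)C(C(=O)OC)=C(c2ccc(O[Si](C(C)C)(C(C)C)C(C)C)cc2)C2C1C1C=CC2C1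
F5 | step 7 | methyl 3-methyl-6-{4-[(triisopropylsilyl)oxy]phenyl}-2-{[(trifluoromethyl)sulfonyl]oxy}benzoate | COC(=O)c1c(-c2ccc(O[Si](C(C)C)(C(C)C)C(C)C)cc2)ccc(C)c1OS(=O)(=O)C(F)(F)F
F6 | step 7 | methyl 3-(bromomethyl)-6-{4-[(triisopropylsilyl)oxy]phenyl}-2-{[(trifluoromethyl)sulfonyl]oxy}benzoate | COC(=O)c1c(-c2ccc(O[Si](C(C)C)(C(C)C)C(C)C)cc2)ccc(CBr)c1OS(=O)(=O)C(F)(F)F
F7 | step 7 | methyl 3-(hydroxymethyl)-6-{4-[(triisopropylsilyl)oxy]phenyl}-2-{[(trifluoromethyl)sulfonyl]oxy}benzoate | COC(=O)c1c(-c2ccc(O[Si](C(C)C)(C(C)C)C(C)C)cc2)ccc(CO)c1OS(=O)(=O)C(F)(F)F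
F8 | step 9 | methyl 3-({[tert-butyl(dimethyl)silyl]oxy}methyl)-6-{4-[(triisopropylsilyl)oxy]phenyl}-2-({4-[(triisopropylsilyl)oxy]phenyl}ethynyl)benzoate | COC(=O)c1c(-c2ccc(O[Si](C(C)C)(C(C)C)C(C)C)cc2)ccc(CO[Si](C)(C)C(C)(C)C)c1C#Cc1ccc(O[Si](C(C)C)(C(C)C)C(C)C)cc1
F9 | step 9 | [3-({[tert-butyl(dimethyl)silyl]oxy}methyl)-6-{4-[(triisopropylsilyl)oxy]phenyl}-2-({4-[(triisopropylsilyl)oxy]phenyl}ethynyl)phenyl]methanol | OCc1c(-c2ccc(O[Si](C(C)C)(C(C)C)C(C)C)cc2)ccc(CO[Si](C)(C)C(C)(C)C)c1C#Cc1ccc(O[Si](C(C)C)(C(C)C)C(C)C)cc1
F10 | step 9 | 3-({[tert-butyl(dimethyl)silyl]oxy}methyl)-6-{4-[(triisopropylsilyl)oxy]phenyl}-2-({4-[(triisopropylsilyl)oxy]phenyl}ethynyl)benzaldehyde | O=Cc1c(-c2ccc(O[Si](C(C)C)(C(C)C)C(C)C)cc2)ccc(CO[Si](C)(C)C(C)(C)C)c1C#Cc1ccc(O[Si](C(C)C)(C(C)C)C(C)C)cc1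
F11 | step 9 | [3-({[tert-butyl(dimethyl)silyl]oxy}methyl)-6-{4-[(triisopropylsilyl)oxy]phenyl}-2-({4-[(triisopropylsilyl)oxy]phenyl}ethynyl)phenyl]{4-[(triisopropylsilyl)oxy]phenyl}methanol (racemic) | OC(c1ccc(O[Si](C(C)C)(C(C)C)C(C)C)cc1)c1c(-c2ccc(O[Si](C(C)C)(C(C)C)C(C)C)cc2)ccc(CO[Si](C)(C)C(C)(C)C)c1C#Cc1ccc(O[Si](C(C)C)(C(C)C)C(C)C)cc1
F12 | step 9 | [3-({[tert-butyl(dimethyl)silyl]oxy}methyl)-6-{4-[(triisopropylsilyl)oxy]phenyl}-2-({4-[(triisopropylsilyl)oxy]phenyl}ethynyl)phenyl]{4-[(triisopropylsilyl)oxy]phenyl}methanone | O=C(c1ccc(O[Si](C(C)C)(C(C)C)C(C)C)cc1)c1c(-c2ccc(O[Si](C(C)C)(C(C)C)C(C)C)cc2)ccc(CO[Si](C)(C)C(C)(C)C)c1C#Cc1ccc(O[Si](C(C)C)(C(C)C)C(C)C)cc1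
F13 | step 9 | [3-({[tert-butyl(dimethyl)silyl]oxy}methyl)-6-{4-[(triisopropylsilyl)oxy]phenyl}-2-({4-[(triisopropylsilyl)oxy]phenyl}ethynyl)phenyl]bis{4-[(triisopropylsilyl)oxy]phenyl}methanol | OC(c1ccc(O[Si](C(C)C)(C(C)C)C(C)C)cc1)(c1ccc(O[Si](C(C)C)(C(C)C)C(C)C)cc1)c1c(-c2ccc(O[Si](C(C)C)(C(C)C)C(C)C)cc2)ccc(CO[Si](C)(C)C(C)(C)C)c1C#Cc1ccc(O[Si](C(C)C)(C(C)C)C(C)C)cc1
A1 | alternative 1 | ethyl 5,5-bis(4-methoxyphenyl)-3-oxopentanoate | CCOC(=O)CC(=O)CC(c1ccc(OC)cc1)c1ccc(OC)cc1
A2 | alternative 1 | 1-(4-methoxyphenyl)prop-2-en-1-one | C=CC(=O)c1ccc(OC)cc1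
A3 | alternative 1 | ethyl 3-[bis(4-methoxyphenyl)methyl]-4-(4-methoxyphenyl)-2-oxocyclohex-3-ene-1-carboxylate (racemic) | CCOC(=O)C1CCC(c2ccc(OC)cc2)=C(C(c2ccc(OC)cc2)c2ccc(OC)cc2)C1=O
A4 | alternative 2 | 5-(4-methoxyphenyl)penta-2,4-diyn-1-yl 4,4-bis(4-methoxyphenyl)-4-[(trimethylsilyl)oxy]but-2-ynoate | COc1ccc(C#CC#CCOC(=O)C#CC(O[Si](C)(C)C)(c2ccc(OC)cc2)c2ccc(OC)cc2)cc1
A5 | alternative 2 | 7-[bis(4-methoxyphenyl)(trimethylsilyloxy)methyl]-6-(4-methoxyphenyl)isobenzofuran-1(3H)-one | O=C1OCc2ccc(-c3ccc(OC)cc3)c(C(O[Si](C)(C)C)(c3ccc(OC)cc3)c3ccc(OC)cc3)c12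
A6 | alternative 3 | prop-2-yn-1-yl 4-[bis(4-methoxyphenyl)methyl]-5-(4-methoxyphenyl)-2-oxo-2H-pyran-3-carboxylate | C#CCOC(=O)C1=C(C(c2ccc(OC)cc2)c2ccc(OC)cc2)C(c2ccc(OC)cc2)=COC1=O
A7 | alternative 3 | 7-[bis(4-methoxyphenyl)methyl]-6-(4-methoxyphenyl)isobenzofuran-1(3H)-one | O=C1OCc2ccc(-c3ccc(OC)cc3)c(C(c3ccc(OC)cc3)c3ccc(OC)cc3)c12
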